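Readings and results are calculated with constants of no real substance; noise was put on by code.

In a one-step world a flask has one product and one time constant. This flask has two products, and you want to know how their ratio r = [isomer of the product]/[target] moves with time.

| flask | substrate | reagent | catalyst | remark | time |
|---|---|---|---|---|---|
| midnight | 0.80 M | 1.6 M | 2 mM | run made earlier |  |
| dusk | 0.80 M | 1.6 M | 8 mM | run made earlier |  |
| flask | 0.80 M | 1.60 M | 4.0 mM |  | 2.0 h |

- midnight (time / min: isomer of the product / %, target / %, substrate / %): 8.00: 2, 8, 86; 25.0: 4, 26, 67; 40.0: 9, 32, 58; 60.0: 14, 37, 50; 90.0: 19, 38, 44
- dusk (time / min: isomer of the product / %, target / %, substrate / %): 8.00: 1, 13, 87; 15.0: 4, 15, 77; 25.0: 9, 21, 64; 50.0: 18, 27, 56; 90.0: 33, 30, 39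

(readings scatter by 1.5 percentage points)

1. ratio of isomer of the product to target at 30 s
2. ratio of isomer of the product to target at 8.0 min
3. ratio of isomer of the product to target at 2.0 h

Two forward steps that draw on the same substrate and reagent with the same order split them in the ratio of their rate constants, whatever the concentrations. So r at time zero is a selectivity factor. At 90.0 min substrate reads 44% in the midnight run and 39% in the dusk run, close together, yet isomer reads 33% in the dusk run with its 8 mM of catalyst, more than the 19% in the midnight run with 2 mM. I therefore read the catalyst as turning target into isomer, on top of whatever forms directly.

You can take the two ends apart and join them with a straight line, r = s + gt. In the midnight run, the readings have r climb at 0.00438 /min between 40.0 min and 90.0 min, and this line meets time zero at 0.106. In the dusk run, the readings have r climb at 0.00952 /min between 25.0 min and 50.0 min, and its line meets time zero at 0.190. Their mean, the starting ratio s of the two direct routes, is 0.148, a rough reading given the scatter of 1.5 percentage points. The 4.0 mM of this flask is the geometric mean of the two catalyst charges, so if the slope follows a power law in catalyst, the slope of this flask is the geometric mean of the two slopes, 0.00645 /min. My reckoning is then r = 0.151 at 30 s, 0.200 at 8.0 min and 0.922 at 2.0 h, the last an extrapolation, later than the latest reading.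

The forecast gives 0.005, 0.07 and 0.95, on the view that the ratio “starts near zero and climbs”, where my line starts at 0.148. The flask gives 0.146, 0.184 and 0.986.

    substrate + reagent ⇌ target (K = 0.850 /M, k = 0.690 /M/h)
    substrate + reagent ⇌ isomer of the product (K = 1.90 /M, k = 0.0990 /M/h)
    target + catalyst ⇌ isomer of the product + catalyst, rate k3*[catalyst]*[target] forward; the back reaction follows from the equilibrium constant (k = 110 /M/h)

At the start the forward direct step to target uses substrate 7.0 times as fast as the forward direct step to the isomer; beside s = 0.148, this flask stands at 0.146 at 30 s and a neighbour flask charged with 0.0024 M of catalyst at 0.145. In this flask the catalysed step between target and isomer, taken alone with both directions together, has a relaxation half-life of 1.09 h at 2.00 h, shorter than the run of 2.0 h, and by then r stands at 0.986 in this flask against 0.736 in the neighbour flask.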